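Slowness is a reading like any other, and the theta run, which is the flask asked about followed so far, offers one.

| flask | substrate | partner | other conformer | temperature | remark | time |
|---|---|---|---|---|---|---|
| theta | 0.10 M | 0.70 equiv | 0.10 equiv | −20 °C | the very flask that is asked about, followed so far |  |
| beta | 0.10 M | 0.70 equiv | 0.15 equiv | −35 °C | run made earlier |  |
| flask | 0.10 M | 0.700 equiv | 0.100 equiv | −20 °C |  | 8.0 d |

| run | time / d | target / % | substrate / % |
|---|---|---|---|
| theta | 0.625 | 12.0 | 81.3 |
| theta | 1.67 | 14.1 | 77.7 |
| theta | 3.00 | 16.0 | 76.2 |
| theta | 8.00 | 17.3 | 74.6 |
| beta | 0.417 | 2.2 | 86.7 |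
| beta | 1.25 | 4.8 | 85.2 |
| beta | 2.00 | 7.0 | 83.6 |
| beta | 4.00 | 10.0 | 77.8 |

(each reading ± 0.5 percentage points)

- teal: change nothing and wait 8.0 d more
- amber: at 8.0 d raise the temperature by 20 K, then wait 8.0 d
- ochre: at 8.0 d add partner, 50.0% of the amount charged, then wait 8.0 d
- grey: at 8.0 d take out 90% of the target then present, then wait 8.0 d

- what is taken out of target is counted as made
- what was read earlier has a scatter of 0.5 percentage points, one standard deviation
- additions bring no volume worth counting

- target, in percent of the substrate and other conformer together first charged, at 8.0 d
- the remedy with the largest gain of target, or "none" below 2 percentage points (teal / amber / ochre / grey / none)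
- target present, with what was taken out counted in, in percent of the substrate and other conformer together first charged, after teal
- target present, with what was taken out counted in, in percent of the substrate and other conformer together first charged, after grey

Take target to come from one substrate and one partner, with a pace of k[substrate][partner]. The theta run then looks contradictory. Target gained 12.0% in the first 0.625 d but 1.3 percentage points in the last 5.00 d, a pace 73.8 times lower. Yet substrate still reads 74.6%, and subtracting target from the charge leaves 72.8% of the partner.

Dividing each pace by its substrate reading clears this up. The late value over the early one is the working share, the fraction of the first window's [partner] still reacting late: it reads 1.48%, far below the 72.8% promised by subtraction. The reckoning committed to here is that partner has left the working pool by some other way, and that target has no place in the pace.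

So now is the reading, 17.3%. Teal, holding the late pace, adds 2.1 points, giving 19.4%, and grey gives the same. Ochre, scaling the target made so far by the added partner, adds 8.7 points. Amber scales the late pace by the first-window ratio between −35 °C and −20 °C, 3.64, a rough ratio since those runs also differ in other conformer, 0.15 equiv against 0.10 equiv. Stretched to the rise, it adds 12 points, more than ochre. Amber is the choice of this reckoning, which rests on a late gain read with a scatter of 0.5 points at each end.

The forecast gives 17.2%, 17.5% after teal, 27% after grey and names grey, calling the flask “essentially at equilibrium, and waiting gains almost nothing”, and so it differs from the reckoning above on teal, on grey and on the best remedy.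

The simulation gives 17.5%, 20.0% after teal, 20.0% after grey and amber as best, with amber gaining 21 points against the 12 points reckoned.

    substrate ⇌ other conformer (K = 0.0450, k = 5.50 × 10⁻⁴ min⁻¹, Ea = 87.0 kJ mol⁻¹, ΔH = −7.00 kJ mol⁻¹)
    substrate + partner → target (k = 0.00480 L mol⁻¹ min⁻¹, Ea = 67.0 kJ mol⁻¹)
    partner + other conformer → isomer of the product (k = 0.0260 L mol⁻¹ min⁻¹, Ea = 46.0 kJ mol⁻¹)
    partner ⇌ dormant form (K = 28.0, k = 9.10 × 10⁻⁴ min⁻¹, Ea = 80.0 kJ mol⁻¹, ΔH = −21.0 kJ mol⁻¹)
    2 partner → homo dimer (k = 0.00710 L mol⁻¹ min⁻¹, Ea = 61.0 kJ mol⁻¹)
    (constants at −20 °C)

The working share read at 1.48% goes with a flask that at 8.00 d holds partner, the limiting reagent, at 0.948% of its own charge and dormant form at 0.0286 M. At that time partner enters the dormant form 2.3 times as fast as it enters target, the way back from the dormant form not counted. In a neighbour flask with 0.420 equiv of partner, the same 1.48% on a first-window pace scaled to that charge makes the last 5.00 d worth 0.78 points, and target as a whole, scaled to the charge, should stand at 10.4%. The computed flask gives 11.8%.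

The data were computed from invented constants, noise included.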